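The tetrahydroisoquinoline is opened at the N2–C1 bond. In ring A the C8 hydroxyl lies ortho and the C6 methoxyl para to C8a, so a C1 carbinol ionises under acid to an ortho-quinone methide (its protonated form is a doubly oxygen-stabilised benzylic cation). In one operation trifluoroacetic acid removes the Boc group from the C3 amine and triggers this ionisation; the amine closes the ring at C1, and because closure is reversible the C3 methyl should steer C1 to the trans (1R,3R) isomer. The precursor is an open-chain biaryl: a 2-(1-hydroxyethyl)phenol carrying the naphthyl group and an (R)-2-(Boc-amino)propyl chain derived from D-alaninol.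

Key step: step 10

Remark (assumption): the SMILES fixes C1 and C3 (both R) but gives no descriptor for the C5–C8' biaryl axis; the route sets C1 and C3 and carries both rotamers about that axis from step 8 on, to be separated on the final product if a single rotamer is wanted.

Step 1
Reactants: 1 1-bromo-3-methoxy-5-methylbenzene; 2 2-methoxyfuran
Product: 5 4,5-dimethoxy-7-methylnaphthalen-1-ol, via 3-methoxy-5-methylbenzyne 3 (not isolated), via epoxynaphthalene cycloadduct 4 (not isolated)
Conditions: LDA, 2 (3 equiv), THF, −78 °C → rt; then 1 M HCl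
Reagents that add atoms: none
Why: Lithiation between bromine and methoxyl and loss of LiBr give the aryne, which undergoes a Diels–Alder reaction with the furan in the head-to-head sense (the unsubstituted, more nucleophilic furan carbon bonds to the aryne carbon remote from the methoxyl, so the furan methoxy carbon ends up peri to the aryl methoxyl), and the bridgehead acetal opens on acid to the 4-methoxy-1-naphthol.

Step 2
Reactants: 5 4,5-dimethoxy-7-methylnaphthalen-1-ol
Product: 6 4,5-dimethoxy-7-methylnaphthalen-1-yl trifluoromethanesulfonate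
Conditions: Tf2O, pyridine, CH2Cl2, 0 °C
Reagents that add atoms: trifluoromethanesulfonic anhydride, O=S(=O)(OS(=O)(=O)C(F)(F)F)C(F)(F)F
Why: O-Sulfonylation of the naphthol turns the oxygen left by the benzannulation into the cross-coupling handle at the future C8' and removes the air-sensitive 4-methoxy-1-naphthol at once.

Step 3
Reactants: 7 1-bromo-3,5-dimethoxybenzene
Product: 8 2-bromo-4,6-dimethoxybenzaldehyde
Conditions: POCl3, DMF, 0 → 90 °C; then aq. NaOAc
Reagents that add atoms: N,N-dimethylformamide, CN(C)C=O; water, O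
Why: Vilsmeier–Haack formylation of the doubly activated arene should go mainly para to one methoxyl and ortho to the other at the position next to bromine, the minor isomer formylated between the two methoxyls being removed by crystallisation.

Step 4
Reactants: 8 2-bromo-4,6-dimethoxybenzaldehyde
Product: 9 2-bromo-6-hydroxy-4-methoxybenzaldehyde
Conditions: BCl3, CH2Cl2, −78 → 0 °C; then H2O
Reagents that add atoms: none
Why: Chelation-controlled ether cleavage, in which BCl3 binds the formyl oxygen and the ortho methoxyl in a six-membered chelate and cleaves only that methyl ether, differentiates the future C8 hydroxyl from the C6 methoxyl.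

Step 5
Reactants: 10 tert-butyl N-[(2R)-1-hydroxypropan-2-yl]carbamate (N-Boc-D-alaninol)
Product: 11 tert-butyl N-[(2R)-1-iodopropan-2-yl]carbamate
Conditions: I2, PPh3, imidazole, CH2Cl2, 0 °C → rt
Reagents that add atoms: iodine, II
Why: Appel-type iodination of the primary alcohol leaves the stereocentre untouched, so the configuration that becomes C3 is taken from D-alaninol.

Step 6
Reactants: 11 tert-butyl N-[(2R)-1-iodopropan-2-yl]carbamate; 9 2-bromo-6-hydroxy-4-methoxybenzaldehyde
Product: 13 tert-butyl N-[(2R)-1-(2-formyl-3-hydroxy-5-methoxyphenyl)propan-2-yl]carbamate, via alkylzinc iodide 12 (not isolated)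
Conditions: Zn dust, I2 (cat.), DMF, rt; then 9, Pd2(dba)3, SPhos, rt → 50 °C
Reagents that add atoms: none
Why: Zinc insertion gives a carbamate-stabilised β-amino alkylzinc iodide and Negishi coupling with the aryl bromide, activated by its ortho formyl group, forms the C4–C4a bond; alkylzinc halides do not add to the aldehyde, are protonated only slowly by the phenol in DMF, and SPhos favours reductive elimination over β-hydride elimination.

Step 7
Reactants: 13 tert-butyl N-[(2R)-1-(2-formyl-3-hydroxy-5-methoxyphenyl)propan-2-yl]carbamate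
Product: 14 tert-butyl N-[(2R)-1-(6-bromo-2-formyl-3-hydroxy-5-methoxyphenyl)propan-2-yl]carbamate
Conditions: NBS, MeCN, −20 → 0 °C
Reagents that add atoms: N-bromosuccinimide, O=C1CCC(=O)N1Br
Why: Electrophilic aromatic bromination should occur para to the chelated phenol and ortho to the methoxyl (the future C5) in preference to the position between hydroxyl and methoxyl, as in the halogenation of 2-hydroxy-4-methoxybenzaldehydes.

Step 8
Reactants: 6 4,5-dimethoxy-7-methylnaphthalen-1-yl trifluoromethanesulfonate; 14 tert-butyl N-[(2R)-1-(6-bromo-2-formyl-3-hydroxy-5-methoxyphenyl)propan-2-yl]carbamate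
Product: 16 tert-butyl N-[(2R)-1-[6-(4,5-dimethoxy-7-methylnaphthalen-1-yl)-2-formyl-3-hydroxy-5-methoxyphenyl]propan-2-yl]carbamate, via naphthyl pinacol boronate 15 (not isolated)
Conditions: B2pin2, PdCl2(dppf), KOAc, 1,4-dioxane, 90 °C; then 14, Pd(OAc)2, SPhos, aq. K3PO4, 100 °C
Reagents that add atoms: none
Why: Miyaura borylation of the triflate is followed in the same flask by Suzuki–Miyaura coupling, for which the bulky electron-rich SPhos ligand suits a tri-ortho-substituted biaryl; the new axis forms as both rotamers.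

Step 9
Reactants: 16 tert-butyl N-[(2R)-1-[6-(4,5-dimethoxy-7-methylnaphthalen-1-yl)-2-formyl-3-hydroxy-5-methoxyphenyl]propan-2-yl]carbamate
Product: 17 tert-butyl N-[(2R)-1-[6-(4,5-dimethoxy-7-methylnaphthalen-1-yl)-3-hydroxy-2-(1-hydroxyethyl)-5-methoxyphenyl]propan-2-yl]carbamate
Conditions: MeMgBr (4 equiv), THF, −20 → 0 °C; aq. NH4Cl; used crude
Reagents that add atoms: methylmagnesium bromide, C[Mg]Br
Why: Grignard addition to the aldehyde, after the first two equivalents have deprotonated phenol and carbamate, installs the C1 methyl group; the new carbinol centre forms as a mixture, which is of no consequence because step 10 ionises it.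

Step 10
Reactants: 17 tert-butyl N-[(2R)-1-[6-(4,5-dimethoxy-7-methylnaphthalen-1-yl)-3-hydroxy-2-(1-hydroxyethyl)-5-methoxyphenyl]propan-2-yl]carbamate
Product: 20 (1R,3R)-5-(4,5-dimethoxy-7-methylnaphthalen-1-yl)-6-methoxy-1,3-dimethyl-1,2,3,4-tetrahydroisoquinolin-8-ol, via amino alcohol 18 (not isolated), via ortho-quinone methide 19 (not isolated)
Conditions: TFA, CH2Cl2 (0.01 M), 0 → 40 °C; then aq. NaHCO3
Reagents that add atoms: none
Why: TFA cleaves the Boc group and ionises the C1 carbinol, which sits ortho to the C8 hydroxyl and para to the C6 methoxyl, to the ortho-quinone methide 19 (in acid its O-protonated form, a benzylic cation), and the C3 amine adds to C1. The closest known reaction types are the aza-Michael addition of amines to ortho-quinone methides generated from ortho-hydroxybenzyl alcohols and the acid-mediated SN1 cyclisation of amino benzylic alcohols to 1-substituted tetrahydroisoquinolines. The nitrogen ring closes in the 6-endo-trig mode, nitrogen attacking the exocyclic terminus C1 of the C8a=C1 bond so that ring A rearomatises. C1 is set under thermodynamic control by the C3 stereocentre: the N2–C1 bond of this ortho-hydroxy, para-methoxy benzylic ammonium ion should re-ionise in TFA (as in the acid epimerisation of 1,3-disubstituted tetrahydro-β-carbolines), and the trans isomer, with the C1 methyl pseudoaxial away from the C8 oxygen and the C3 methyl equatorial, should be the more stable. The step needs intramolecular capture by nitrogen to outrun intermolecular C-alkylation of electron-rich rings by the cation, which high dilution and the lack of any other internal nucleophile within reach of C1 should secure.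

Step 11
Reactants: 20 (1R,3R)-5-(4,5-dimethoxy-7-methylnaphthalen-1-yl)-6-methoxy-1,3-dimethyl-1,2,3,4-tetrahydroisoquinolin-8-ol
Product: 21 ancistrocongoline B, (1R,3R)-5-(4,5-dimethoxy-7-methylnaphthalen-1-yl)-6-methoxy-1,2,3-trimethyl-1,2,3,4-tetrahydroisoquinolin-8-ol
Conditions: aq. HCHO, NaBH(OAc)3, ClCH2CH2Cl, rt
Reagents that add atoms: formaldehyde, C=O
Why: Reductive amination of the secondary amine with formaldehyde touches neither stereocentre, and a transient N,O-methylene acetal with the C8 phenol, if it forms, is reduced to the same N-methyl product.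

Compound list
1 | 1-bromo-3-methoxy-5-methylbenzene | COc1cc(C)cc(Br)c1 | starting material
2 | 2-methoxyfuran | COc1ccco1 | starting material
3 | 3-methoxy-5-methylbenzyne | COC1=CC(C)=CC#C1 | intermediate
4 | 1,8-dimethoxy-6-methyl-1,4-dihydro-1,4-epoxynaphthalene (racemic) | COC12OC(C=C1)c1cc(C)cc(OC)c12 | intermediate
5 | 4,5-dimethoxy-7-methylnaphthalen-1-ol | COc1ccc(O)c2cc(C)cc(OC)c12 | intermediate
6 | 4,5-dimethoxy-7-methylnaphthalen-1-yl trifluoromethanesulfonate | COc1ccc(OS(=O)(=O)C(F)(F)F)c2cc(C)cc(OC)c12 | intermediate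
7 | 1-bromo-3,5-dimethoxybenzene | COc1cc(Br)cc(OC)c1 | starting material
8 | 2-bromo-4,6-dimethoxybenzaldehyde | COc1cc(Br)c(C=O)c(OC)c1 | intermediate
9 | 2-bromo-6-hydroxy-4-methoxybenzaldehyde | COc1cc(O)c(C=O)c(Br)c1 | intermediate
10 | tert-butyl N-[(2R)-1-hydroxypropan-2-yl]carbamate (N-Boc-D-alaninol) | C[C@H](CO)NC(=O)OC(C)(C)C | starting material
11 | tert-butyl N-[(2R)-1-iodopropan-2-yl]carbamate | C[C@H](CI)NC(=O)OC(C)(C)C | intermediate
12 | [(2R)-2-(tert-butoxycarbonylamino)propyl]zinc iodide | C[C@H](C[Zn]I)NC(=O)OC(C)(C)C | intermediate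
13 | tert-butyl N-[(2R)-1-(2-formyl-3-hydroxy-5-methoxyphenyl)propan-2-yl]carbamate | COc1cc(O)c(C=O)c(C[C@@H](C)NC(=O)OC(C)(C)C)c1 | intermediate
14 | tert-butyl N-[(2R)-1-(6-bromo-2-formyl-3-hydroxy-5-methoxyphenyl)propan-2-yl]carbamate | COc1cc(O)c(C=O)c(C[C@@H](C)NC(=O)OC(C)(C)C)c1Br | intermediate
15 | 2-(4,5-dimethoxy-7-methylnaphthalen-1-yl)-4,4,5,5-tetramethyl-1,3,2-dioxaborolane | COc1ccc(B2OC(C)(C)C(C)(C)O2)c2cc(C)cc(OC)c12 | intermediate
16 | tert-butyl N-[(2R)-1-[6-(4,5-dimethoxy-7-methylnaphthalen-1-yl)-2-formyl-3-hydroxy-5-methoxyphenyl]propan-2-yl]carbamate (both axis rotamers) | COc1cc(O)c(C=O)c(C[C@@H](C)NC(=O)OC(C)(C)C)c1-c1ccc(OC)c2c(OC)cc(C)cc12 | intermediate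
17 | tert-butyl N-[(2R)-1-[6-(4,5-dimethoxy-7-methylnaphthalen-1-yl)-3-hydroxy-2-(1-hydroxyethyl)-5-methoxyphenyl]propan-2-yl]carbamate (mixture at the carbinol carbon) | COc1cc(O)c(C(C)O)c(C[C@@H](C)NC(=O)OC(C)(C)C)c1-c1ccc(OC)c2c(OC)cc(C)cc12 | intermediate
18 | 3-[(2R)-2-aminopropyl]-4-(4,5-dimethoxy-7-methylnaphthalen-1-yl)-2-(1-hydroxyethyl)-5-methoxyphenol | COc1cc(O)c(C(C)O)c(C[C@@H](C)N)c1-c1ccc(OC)c2c(OC)cc(C)cc12 | intermediate
19 | 5-[(2R)-2-aminopropyl]-4-(4,5-dimethoxy-7-methylnaphthalen-1-yl)-6-ethylidene-3-methoxycyclohexa-2,4-dien-1-one (ortho-quinone methide) | CC=C1C(=O)C=C(OC)C(=C1C[C@@H](C)N)c1ccc(OC)c2c(OC)cc(C)cc12 | intermediate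
20 | (1R,3R)-5-(4,5-dimethoxy-7-methylnaphthalen-1-yl)-6-methoxy-1,3-dimethyl-1,2,3,4-tetrahydroisoquinolin-8-ol | COc1cc(O)c2c(c1-c1ccc(OC)c3c(OC)cc(C)cc13)C[C@@H](C)N[C@@H]2C | intermediate
21 | ancistrocongoline B, (1R,3R)-5-(4,5-dimethoxy-7-methylnaphthalen-1-yl)-6-methoxy-1,2,3-trimethyl-1,2,3,4-tetrahydroisoquinolin-8-ol | COc1cc(O)c2c(c1-c1ccc(OC)c3c(OC)cc(C)cc13)C[C@@H](C)N(C)[C@@H]2C | target

Total step count: 11. Longest linear sequence: 8 steps (steps 3, 4, 6, 7, 8, 9, 10 and 11, from 7 to 21).

Steps most likely to fail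

Step 10. Equilibration at C1 may stay incomplete, leaving part of the material as the kinetically closed cis isomer, and the benzylic cation may alkylate electron-rich rings of a second molecule. The fallback sets out from 17 and keeps the same ring-closing bond but sets C1 by hydride delivery. Oxidation of the benzylic alcohol (MnO2, CH2Cl2) would give the aryl methyl ketone tert-butyl N-[(2R)-1-[2-acetyl-6-(4,5-dimethoxy-7-methylnaphthalen-1-yl)-3-hydroxy-5-methoxyphenyl]propan-2-yl]carbamate F1. TFA then removes the Boc group and the amine condenses with the ketone to the cyclic imine (3R)-5-(4,5-dimethoxy-7-methylnaphthalen-1-yl)-6-methoxy-1,3-dimethyl-3,4-dihydroisoquinolin-8-ol F2. Reduction with LiAlH4/AlMe3 in THF at −78 °C, the combination known to deliver hydride trans-selectively to 1,3-dimethyl-3,4-dihydroisoquinolines, comes back to the route at 20.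

Step 8. Oxidative addition into the hindered C–Br bond, which lies para to a phenoxide under the basic conditions, may be slower than protodeboronation of the naphthyl boronate. The fallback sets out from 14 and moves the biaryl coupling to the cyclised stage, the substrate class on which 5-halo-6,8-dioxygenated tetrahydroisoquinolines are known to couple with naphthylboron reagents. MeMgBr addition as in step 9 would give tert-butyl N-[(2R)-1-[6-bromo-3-hydroxy-2-(1-hydroxyethyl)-5-methoxyphenyl]propan-2-yl]carbamate F3. TFA as in step 10 closes it to (1R,3R)-5-bromo-6-methoxy-1,3-dimethyl-1,2,3,4-tetrahydroisoquinolin-8-ol F4. Reductive methylation as in step 11 gives (1R,3R)-5-bromo-6-methoxy-1,2,3-trimethyl-1,2,3,4-tetrahydroisoquinolin-8-ol F5, whose tertiary amine cannot undergo N-arylation. Suzuki–Miyaura coupling of F5 with boronate 15 (made from 6 as in step 8; Pd(OAc)2, SPhos, aq. K3PO4) comes back to the route at 21.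

Step 6. The free phenol may protonate the alkylzinc reagent, and the reagent may lose its carbamate by β-elimination before transmetalation. The fallback sets out from 9 and reverses the polarity of the C4–C4a bond construction (aryl nucleophile, sp3 electrophile). Silylation (TBSCl, imidazole) gives 2-bromo-6-[(tert-butyldimethylsilyl)oxy]-4-methoxybenzaldehyde F6, and acetalisation (HC(OMe)3, MeOH, cat. pyridinium tosylate) gives [3-bromo-2-(dimethoxymethyl)-5-methoxyphenoxy](tert-butyl)dimethylsilane F7. Bromine–lithium exchange (n-BuLi, −78 °C), transmetalation with MgBr2·OEt2 and CuI-catalysed SN2 opening of purchased (R)-tert-butyl 4-methyl-1,2,3-oxathiazolidine-3-carboxylate 2,2-dioxide at its CH2–O carbon follow. Hydrolysis of the N-sulfamate and the acetal with 1 M HCl in THF then gives tert-butyl N-[(2R)-1-[3-[(tert-butyldimethylsilyl)oxy]-2-formyl-5-methoxyphenyl]propan-2-yl]carbamate F8. Desilylation with tetrabutylammonium fluoride comes back to the route at 13.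

Further compounds
F1 | step 10 | tert-butyl N-[(2R)-1-[2-acetyl-6-(4,5-dimethoxy-7-methylnaphthalen-1-yl)-3-hydroxy-5-methoxyphenyl]propan-2-yl]carbamate | COc1cc(O)c(C(C)=O)c(C[C@@H](C)NC(=O)OC(C)(C)C)c1-c1ccc(OC)c2c(OC)cc(C)cc12
F2 | step 10 | (3R)-5-(4,5-dimethoxy-7-methylnaphthalen-1-yl)-6-methoxy-1,3-dimethyl-3,4-dihydroisoquinolin-8-ol | COc1cc(O)c2c(c1-c1ccc(OC)c3c(OC)cc(C)cc13)C[C@@H](C)N=C2C
F3 | step 8 | tert-butyl N-[(2R)-1-[6-bromo-3-hydroxy-2-(1-hydroxyethyl)-5-methoxyphenyl]propan-2-yl]carbamate | COc1cc(O)c(C(C)O)c(C[C@@H](C)NC(=O)OC(C)(C)C)c1Br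
F4 | step 8 | (1R,3R)-5-bromo-6-methoxy-1,3-dimethyl-1,2,3,4-tetrahydroisoquinolin-8-ol | COc1cc(O)c2c(c1Br)C[C@@H](C)N[C@@H]2C
F5 | step 8 | (1R,3R)-5-bromo-6-methoxy-1,2,3-trimethyl-1,2,3,4-tetrahydroisoquinolin-8-ol | COc1cc(O)c2c(c1Br)C[C@@H](C)N(C)[C@@H]2C
F6 | step 6 | 2-bromo-6-[(tert-butyldimethylsilyl)oxy]-4-methoxybenzaldehyde | COc1cc(O[Si](C)(C)C(C)(C)C)c(C=O)c(Br)c1
F7 | step 6 | [3-bromo-2-(dimethoxymethyl)-5-methoxyphenoxy](tert-butyl)dimethylsilane | COc1cc(O[Si](C)(C)C(C)(C)C)c(C(OC)OC)c(Br)c1
F8 | step 6 | tert-butyl N-[(2R)-1-[3-[(tert-butyldimethylsilyl)oxy]-2-formyl-5-methoxyphenyl]propan-2-yl]carbamate | COc1cc(O[Si](C)(C)C(C)(C)C)c(C=O)c(C[C@@H](C)NC(=O)OC(C)(C)C)c1
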